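**Retrosynthetic overview**
- Albanin A comes from its tetra-MOM ether by global acidic deprotection in the last step.
- The pyranone ring is the only ring built, and it is closed by forming C4–C3: the A-ring aldehyde, as its carbene-derived Breslow (acyl anion) intermediate, adds 6-exo-dig to an unactivated enyne triple bond. A 1,3-prototropic shift then turns the exocyclic dienone into the 3-prenyl-4H-chromen-4-one.
- The cyclisation precursor comes from a Mitsunobu O-alkylation (O1–C2 bond) of 2-hydroxy-4,6-bis(methoxymethoxy)benzaldehyde with the B-ring enynol.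
- The enynol comes from 2,4-bis(methoxymethoxy)benzaldehyde, ethynyl Grignard and a Sonogashira coupling with 1-bromo-2-methylpropene, which supplies the prenyl carbons. Rings A and B are bought as the hydroxybenzaldehydes.

Assumption: Albanin A has no stereocentre and no stereogenic double bond, so no stereocontrol is needed; the one stereocentre in intermediates 5, 7, 10, 11 and 12 is carried racemic and is erased when C2 becomes sp2.

**Step 1**
Reactants: 1 2,4-dihydroxybenzaldehyde; 2 chloromethyl methyl ether (MOMCl)
Product: 3 2,4-bis(methoxymethoxy)benzaldehyde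
Conditions: NaH (2.4 equiv), MOMCl (2.4 equiv), DMF, 0 °C → rt
Reagents that add atoms: chloromethyl methyl ether, COCCl
Why: Williamson-type O-alkylation (MOM protection) of both phenoxides; NaH ensures the hydrogen-bonded 2-OH also reacts.

**Step 2**
Reactants: 3 2,4-bis(methoxymethoxy)benzaldehyde; 4 ethynylmagnesium bromide
Product: 5 rac-1-[2,4-bis(methoxymethoxy)phenyl]prop-2-yn-1-ol
Conditions: HC≡CMgBr (1.3 equiv), THF, 0 °C → rt; then H2O
Reagents that add atoms: ethynylmagnesium bromide, C#C[Mg]Br
Why: Grignard 1,2-addition to the aldehyde; the carbinol centre is formed racemic on purpose because it later becomes the sp2 C2 of the flavone.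

**Step 3**
Reactants: 5 rac-1-[2,4-bis(methoxymethoxy)phenyl]prop-2-yn-1-ol; 6 1-bromo-2-methylprop-1-ene
Product: 7 rac-1-[2,4-bis(methoxymethoxy)phenyl]-5-methylhex-4-en-2-yn-1-ol
Conditions: PdCl2(PPh3)2 (3 mol %), CuI (5 mol %), Et3N, THF, 40 °C
Reagents that add atoms: 1-bromo-2-methylprop-1-ene, CC(C)=CBr
Why: Sonogashira coupling of the terminal alkyne with a vinyl bromide; the free propargylic alcohol and the MOM ethers are inert under these conditions.

**Step 4**
Reactants: 8 2,4,6-trihydroxybenzaldehyde; 2 chloromethyl methyl ether (MOMCl)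
Product: 9 2-hydroxy-4,6-bis(methoxymethoxy)benzaldehyde
Conditions: MOMCl (2.1 equiv), i-Pr2NEt (2.5 equiv), CH2Cl2, 0 °C → rt
Reagents that add atoms: chloromethyl methyl ether, COCCl
Why: selective MOM protection; the 4-OH and one ortho-OH are alkylated, while the remaining ortho-OH is chelated to the aldehyde and stays free with the mild amine base.

**Step 5**
Reactants: 7 rac-1-[2,4-bis(methoxymethoxy)phenyl]-5-methylhex-4-en-2-yn-1-ol; 9 2-hydroxy-4,6-bis(methoxymethoxy)benzaldehyde
Product: 10 rac-2-({1-[2,4-bis(methoxymethoxy)phenyl]-5-methylhex-4-en-2-yn-1-yl}oxy)-4,6-bis(methoxymethoxy)benzaldehyde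
Conditions: PPh3 (1.3 equiv), DIAD (1.3 equiv), THF, 0 °C → rt
Reagents that add atoms: none
Why: Mitsunobu etherification; the acidic salicylaldehyde-type phenol displaces the activated secondary propargylic alcohol, which has no β-hydrogen to eliminate, and the racemic centre is irrelevant.

**Step 6**
Reactants: 10 rac-2-({1-[2,4-bis(methoxymethoxy)phenyl]-5-methylhex-4-en-2-yn-1-yl}oxy)-4,6-bis(methoxymethoxy)benzaldehyde
Product: 13 2-[2,4-bis(methoxymethoxy)phenyl]-5,7-bis(methoxymethoxy)-3-(3-methylbut-2-en-1-yl)-4H-chromen-4-one, via Breslow intermediate 11 (not isolated), via exocyclic dienone 12 (not isolated)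
Conditions: 3-mesityl-5,6,7,8-tetrahydro-4H-cyclohepta[d]thiazol-3-ium perchlorate (20 mol %), K2CO3 (40 mol %), THF, 70 °C; then DBU (0.3 equiv), 40 °C, one pot
Reagents that add atoms: none
Why: Proposed new method: the thiazol-2-ylidene adds to the aldehyde of 10 to give Breslow intermediate 11, whose former carbonyl carbon, now nucleophilic, attacks the proximal alkyne carbon in a concerted Conia-ene-like 6-exo-dig transition state with syn transfer of the enol O–H to the distal carbon, releasing the carbene and (E)-dienone 12, which DBU converts by deprotonation of the benzylic, allylic C2–H and kinetic reprotonation at the central carbon of the pentadienyl anion into the pyranone 13 (C2 centre erased, skipped prenyl alkene kept); the closest known reactions are the carbene-catalysed intramolecular hydroacylation of unactivated alkynes in 2-(propargyloxy)benzaldehydes (a Stetter-type reaction) and the base-mediated isomerisation of 3-benzylideneflavanones to 3-benzylflavones.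

**Step 7**
Reactants: 13 2-[2,4-bis(methoxymethoxy)phenyl]-5,7-bis(methoxymethoxy)-3-(3-methylbut-2-en-1-yl)-4H-chromen-4-one
Product: 14 Albanin A, 2-(2,4-dihydroxyphenyl)-5,7-dihydroxy-3-(3-methylbut-2-en-1-yl)-4H-chromen-4-one
Conditions: 3 M aq HCl/MeOH (1:5), 50 °C
Reagents that add atoms: none
Why: acid-catalysed acetal exchange removes all four MOM groups; the 3-prenyl group cannot form a six-membered chroman with any of the phenols, so it survives the mild acid, and the product has no stereocentre.

**Compound list**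
1 | 2,4-dihydroxybenzaldehyde | O=Cc1ccc(O)cc1O | starting material
2 | chloromethyl methyl ether | COCCl | starting material
3 | 2,4-bis(methoxymethoxy)benzaldehyde | O=Cc1ccc(OCOC)cc1OCOC | intermediate
4 | ethynylmagnesium bromide | C#C[Mg]Br | starting material
5 | rac-1-[2,4-bis(methoxymethoxy)phenyl]prop-2-yn-1-ol | C#CC(O)c1ccc(OCOC)cc1OCOC | intermediate
6 | 1-bromo-2-methylprop-1-ene | CC(C)=CBr | starting material
7 | rac-1-[2,4-bis(methoxymethoxy)phenyl]-5-methylhex-4-en-2-yn-1-ol | CC(C)=CC#CC(O)c1ccc(OCOC)cc1OCOC | intermediate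
8 | 2,4,6-trihydroxybenzaldehyde | O=Cc1c(O)cc(O)cc1O | starting material
9 | 2-hydroxy-4,6-bis(methoxymethoxy)benzaldehyde | O=Cc1c(O)cc(OCOC)cc1OCOC | intermediate
10 | rac-2-({1-[2,4-bis(methoxymethoxy)phenyl]-5-methylhex-4-en-2-yn-1-yl}oxy)-4,6-bis(methoxymethoxy)benzaldehyde | CC(C)=CC#CC(Oc1cc(OCOC)cc(OCOC)c1C=O)c1ccc(OCOC)cc1OCOC | intermediate
11 | Breslow intermediate (enaminol adduct of aldehyde 10 and the N-mesityl cycloheptathiazol-2-ylidene, racemic) | OC(c1c(OC(C#CC=C(C)C)c2ccc(OCOC)cc2OCOC)cc(OCOC)cc1OCOC)=C1SC2=C(CCCCC2)N1c1c(C)cc(C)cc1C | intermediate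
12 | (E)-2-[2,4-bis(methoxymethoxy)phenyl]-5,7-bis(methoxymethoxy)-3-(3-methylbut-2-en-1-ylidene)chroman-4-one (racemic at C2) | CC(C)=C/C=C1/C(=O)c2c(OCOC)cc(OCOC)cc2OC1c1ccc(OCOC)cc1OCOC | intermediate
13 | 2-[2,4-bis(methoxymethoxy)phenyl]-5,7-bis(methoxymethoxy)-3-(3-methylbut-2-en-1-yl)-4H-chromen-4-one | CC(C)=CCc1c(-c2ccc(OCOC)cc2OCOC)oc2cc(OCOC)cc(OCOC)c2c1=O | intermediate
14 | Albanin A | CC(C)=CCc1c(-c2ccc(O)cc2O)oc2cc(O)cc(O)c2c1=O | target

**Totals**
Total step count: 7. Longest linear sequence: 6 (steps 1, 2, 3, 5, 6, 7).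

**Three steps most likely to fail**

1. Step 6 is the main risk. The aldehyde of 10 is flanked by two oxygen substituents and is electron-rich, so Breslow formation may be slow. A thermal [1,5]-hydrogen shift in dienone 12 could also give the conjugated 3-(3-methylbut-1-enyl) isomer instead of the prenyl compound. The fallback sets out from 3 and 9 and comes back at 13. Aldehyde 3 is homologated with dimethyl (1-diazo-2-oxopropyl)phosphonate and K2CO3 in MeOH to 1-ethynyl-2,4-bis(methoxymethoxy)benzene F1. Its copper acetylide (n-BuLi, catalytic CuI, THF) is alkylated with prenyl bromide to 2,4-bis(methoxymethoxy)-1-(5-methylhex-4-en-1-yn-1-yl)benzene F2. Rhodium-catalysed oxidative annulation of salicylaldehyde 9 with F2 ([RhCl(cod)]2, C5H2Ph4, Cu(OAc)2·H2O, o-xylene, 120 °C) then gives 13 directly; the acyl group adds to the alkyl-bearing alkyne carbon and the aryl-bearing carbon bonds to oxygen.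

2. Step 5 is the second risk. The activated alcohol of 7 sits on a very electron-rich benzylic, propargylic carbon and may ionise, giving C-alkylation or allenyl ether instead of clean O-alkylation. The fallback sets out from 5 (with 9 and 6) and comes back at 10. Alcohol 5 is acetylated (Ac2O, Et3N, DMAP) to rac-1-[2,4-bis(methoxymethoxy)phenyl]prop-2-yn-1-yl acetate F3. Copper-catalysed propargylic etherification through a copper allenylidene (CuOTf, achiral pybox ligand, i-Pr2NEt, MeCN) with phenol 9 gives rac-2-({1-[2,4-bis(methoxymethoxy)phenyl]prop-2-yn-1-yl}oxy)-4,6-bis(methoxymethoxy)benzaldehyde F4. Sonogashira coupling of F4 with 6 (conditions of step 3) gives 10.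

3. Step 3 is the third risk. Glaser homocoupling or base-mediated redox isomerisation of the propargylic alcohol to an enone can compete with slow oxidative addition of the hindered vinyl bromide. The fallback sets out from 3 and comes back at 7, without palladium. Commercial 3-methylbut-2-enal is converted with CBr4 and PPh3 into 1,1-dibromo-4-methylpenta-1,3-diene F5. Treatment with n-BuLi (2 equiv, THF, −78 °C) gives lithium 4-methylpent-3-en-1-yn-1-ide F6, which is added in the same flask to aldehyde 3 to give 7.

**Further compounds**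
F1 | step 6 | 1-ethynyl-2,4-bis(methoxymethoxy)benzene | C#Cc1ccc(OCOC)cc1OCOC
F2 | step 6 | 2,4-bis(methoxymethoxy)-1-(5-methylhex-4-en-1-yn-1-yl)benzene | CC(C)=CCC#Cc1ccc(OCOC)cc1OCOC
F3 | step 5 | rac-1-[2,4-bis(methoxymethoxy)phenyl]prop-2-yn-1-yl acetate | C#CC(OC(C)=O)c1ccc(OCOC)cc1OCOC
F4 | step 5 | rac-2-({1-[2,4-bis(methoxymethoxy)phenyl]prop-2-yn-1-yl}oxy)-4,6-bis(methoxymethoxy)benzaldehyde | C#CC(Oc1cc(OCOC)cc(OCOC)c1C=O)c1ccc(OCOC)cc1OCOC
F5 | step 3 | 1,1-dibromo-4-methylpenta-1,3-diene | CC(C)=CC=C(Br)Br
F6 | step 3 | lithium 4-methylpent-3-en-1-yn-1-ide | [Li]C#CC=C(C)C
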